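Ustusoic acid B holds its C6 oxygen and the C11 carboxyl on C9 cis (both β) across ring B, C9 being a tertiary carbinol. Joining O6 to C11 reveals a 2-oxabicyclo[2.2.2]oct-5-en-3-one, the formal Diels–Alder adduct of a 3-hydroxy-2-pyranone. Everything rests on one catalytic Michael–aldol [4+2] union of 3-hydroxy-4-methyl-2H-pyran-2-one (7, carrying the future C12 methyl) with 2,4,4-trimethylcyclohex-2-en-1-one (8, ring A with the C4 gem-dimethyl group and C15). It forms C5–C6 and C9–C10, closes ring B and sets C5, C6, C9 and C10. C1 deoxygenation, lactone opening, C5 inversion through the C6 ketone, C12 oxidation and acylation finish the route.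

Key step: step 4

Remark on numbering: bicyclic compounds carry drimane numbering (ring A = C1–C5 and C10; ring B = C5–C10; C11 on C9, C12 on C8, C13/C14 on C4, C15 on C10). β is the face of the C15 methyl; "5β" marks the cis-fused series, and no prefix means 5α-H (trans-fused).

One calibration run settles which pseudo-enantiomer of the cinchona-derived thiourea catalyst in step 4 delivers the enantiomer drawn for 10; the choice changes nothing else.

Step 1
Reactants: 1 methyl 2-(benzyloxy)acetate; 2 4,4-dimethoxybutan-2-one
Product: 4 methyl 2-(benzyloxy)-3-hydroxy-5,5-dimethoxy-3-methylpentanoate (racemic diastereomer mixture), via lithium enolate 3 (not isolated)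
Conditions: LiN(iPr)2 (commercial solution, 1.05 equiv), THF, −78 °C; then 2, −78 °C; AcOH quench
Reagents that add atoms: none
Why: Aldol addition of the lithium enolate of an α-alkoxy ester to the ketone carbonyl at −78 °C, where addition should outrun enolisation of the β-keto acetal, joins the future C2–C3 unit of the pyranone to its C4(Me)–C5–C6 unit; both new stereocentres vanish in step 2, so the mixture is used as such.

Step 2
Reactants: 4 methyl 2-(benzyloxy)-3-hydroxy-5,5-dimethoxy-3-methylpentanoate
Product: 6 3-(benzyloxy)-4-methyl-2H-pyran-2-one, via enal ester 5 (not isolated)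
Conditions: p-toluenesulfonic acid monohydrate (0.2 equiv), wet toluene, 80 → 110 °C, MeOH distilled off
Reagents that add atoms: none
Why: Acid-catalysed acetal cleavage and β-elimination of the tertiary hydroxyl give enal 5, whose dienol lactonises onto the methyl ester with loss of methanol (the known cyclisation of 5-oxopent-2-enoates to 2-pyranones); because the C3 oxygen stays a benzyl ether, no 2-oxo-5-al can arise and Paal–Knorr closure to a furan-2-carboxylate is excluded.

Step 3
Reactants: 6 3-(benzyloxy)-4-methyl-2H-pyran-2-one
Product: 7 3-hydroxy-4-methyl-2H-pyran-2-one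
Conditions: BCl3 (1 M in CH2Cl2, 2 equiv), CH2Cl2, −78 → 0 °C; H2O work-up
Reagents that add atoms: none
Why: Lewis-acid debenzylation in which BCl3 chelates the lactone carbonyl and the neighbouring ether oxygen and chloride removes the benzyl group (known chelation-assisted cleavage of benzyl ethers next to a carbonyl), leaving the 2-pyranone ring intact.

Step 4
Reactants: 7 3-hydroxy-4-methyl-2H-pyran-2-one; 8 2,4,4-trimethylcyclohex-2-en-1-one
Product: 10 9α-hydroxy-1-oxo-5β-drim-7-eno-11,6β-lactone [(5R,6R,9R,10S); rings A/B cis-fused; O–C11(=O) bridge from C6 to C9 on the β-face], via Michael-adduct enolate 9 (not isolated)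
Conditions: epi-quinine- or epi-quinidine-derived [3,5-bis(trifluoromethyl)phenyl]thiourea (20 mol%; the pseudo-enantiomer that gives 10 as drawn), 8 (5 equiv), CH2Cl2, 0.8 GPa, 25 °C
Reagents that add atoms: none
Why: Proposed new method: the quinuclidine nitrogen deprotonates the 3-hydroxyl of 7 while the thiourea hydrogen-bonds the carbonyl of 8; the dienolate adds through pyranone C6 to the enone β-carbon (C5) to give enolate 9, whose carbon C10 then attacks the unmasked pyranone C3 ketone (C9) in an intramolecular aldol. The closest known reaction type is the cinchona-base-catalysed formal [4+2] (Michael–aldol) addition of 3-hydroxy-2-pyranones to enones, acrylates and maleimides, together with pressure-accelerated organocatalytic conjugate additions to β-hindered enones; it has not been shown for an α-methyl, γ,γ-dimethyl cyclohexenone. Ring B is the only new ring and closes in a 6-(enolexo)-exo-trig aldol, which turns the pyranone into the O–C11(=O) bridge of a 2-oxabicyclo[2.2.2]oct-5-en-3-one. C6 and C9 are held on one face of ring B by the two-atom lactone bridge; C5 and C10 must be cis because both bonds form on one face of the ring-A (Z)-alkene; the endo arrangement (ring-A carbonyl beneath the pyranone C4=C5 unit, bound to the catalyst beside the pyranone oxygen) puts the C10 methyl and H-5 on the lactone (β) side; the absolute sense comes from the catalyst covering one enone face. The step needs Michael regioselectivity (pyranone C6 to enone C5), secured by the vinylogous enolate polarity and the unsubstituted β-position, and it needs endo and enone-face selectivity, which rest on two-point binding by the catalyst. The pressure of 0.8 GPa is chosen to offset the steric penalty of bond formation next to the C4 gem-dimethyl group and at the contiguous fully substituted C9 and C10, and to disfavour retro-aldol reversal.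

Step 5
Reactants: 10 9α-hydroxy-1-oxo-5β-drim-7-eno-11,6β-lactone
Product: 11 C1 (4-methylphenyl)sulfonylhydrazone of 10
Conditions: TsNHNH2 (1.5 equiv), pyridinium p-toluenesulfonate (0.1 equiv), MgSO4, ClCH2CH2Cl, 60 °C
Reagents that add atoms: 4-methylbenzenesulfonohydrazide, Cc1ccc(cc1)S(=O)(=O)NN
Why: Acid-catalysed hydrazone formation at the saturated, α-quaternary C1 ketone, feasible on warming; the base-free medium avoids retro-aldol cleavage of the C9–C10 bond of this β-hydroxy ketone.

Step 6
Reactants: 11 C1 tosylhydrazone of 10
Product: 13 9α-hydroxy-5β-drim-7-eno-11,6β-lactone, via tosylhydrazine 12 (not isolated)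
Conditions: catecholborane (3 equiv), CHCl3, 0 → 25 °C; then NaOAc·3H2O, 60 °C
Reagents that add atoms: none
Why: Caglioti-type tosylhydrazone reduction in its catecholborane variant: B–H adds across C=N to give 12 after hydrolysis, acetate expels sulfinate and the diazene loses N2 to leave C1 as CH2; lactone, tertiary alcohol and alkene are inert and no stereocentre of the product is touched.

Step 7
Reactants: 13 9α-hydroxy-5β-drim-7-eno-11,6β-lactone
Product: 14 allyl 6β,9α-dihydroxy-5β-drim-7-en-11-oate
Conditions: K2CO3 (0.3 equiv), allyl alcohol (solvent), 40 °C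
Reagents that add atoms: allyl alcohol (prop-2-en-1-ol), C=CCO
Why: Base-catalysed transesterification opens the strained bridged lactone by acyl–oxygen cleavage (the known alcoholysis of 2-pyranone cycloadducts to cis-4-hydroxycyclohex-2-enecarboxylates), freeing the 6β-hydroxyl with retention and installing an ester removable later under neutral conditions; with C1 reduced no retro-aldol pathway remains.

Step 8
Reactants: 14 allyl 6β,9α-dihydroxy-5β-drim-7-en-11-oate
Product: 15 allyl 9α-hydroxy-6-oxo-5β-drim-7-en-11-oate
Conditions: Dess–Martin periodinane (1.3 equiv), CH2Cl2, 0 → 25 °C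
Reagents that add atoms: none
Why: Dess–Martin oxidation of the secondary allylic C6 alcohol to the Δ7-6-ketone, which makes H-5 removable; the tertiary 9-hydroxyl, the ester and the alkene do not react.

Step 9
Reactants: 15 allyl 9α-hydroxy-6-oxo-5β-drim-7-en-11-oate
Product: 17 allyl 9α-hydroxy-6-oxodrim-7-en-11-oate (5α-H; trans-fused), via dilithium dienolate 16 (not isolated)
Conditions: LiN(iPr)2 (commercial solution, 2.3 equiv), THF, −78 → −40 °C; then AcOH (5 equiv) in THF, −78 °C
Reagents that add atoms: none
Why: Epimerisation by kinetic enolate protonation: the amide base removes the 9-OH proton and then the α′ hydrogen at C5 to give the cross-conjugated dienolate 16, whose only nucleophilic carbon (C5) is protonated irreversibly at −78 °C from the α-face because the β-face is screened by the syn-axial C10 and 4β methyl groups, so the 5α-H (trans) ring fusion results.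

Step 10
Reactants: 17 allyl 9α-hydroxy-6-oxodrim-7-en-11-oate
Product: 18 allyl 6β,9α-dihydroxydrim-7-en-11-oate
Conditions: NaBH4 (1 equiv), CeCl3·7H2O (1 equiv), MeOH, −78 → −40 °C
Reagents that add atoms: none
Why: Luche 1,2-reduction of the enone: hydride reaches C6 from the α-face, opposite the axial C10 and 4β methyl groups, so the new C6 stereocentre carries the axial 6β-hydroxyl; the hindered ester survives at low temperature.

Step 11
Reactants: 18 allyl 6β,9α-dihydroxydrim-7-en-11-oate
Product: 20 allyl 6β,9α-dihydroxy-12-oxodrim-7-en-11-oate, via allylic alcohol 19 (not isolated)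
Conditions: SeO2 (0.5 equiv), t-BuOOH (3 equiv), CH2Cl2, 25 °C; short silica plug; then TEMPO (0.1 equiv), PhI(OAc)2 (1.2 equiv), CH2Cl2, 25 °C
Reagents that add atoms: selenium dioxide, O=[Se]=O (catalytic oxygen carrier); tert-butyl hydroperoxide, CC(C)(C)OO (terminal oxygen source)
Why: Riley-type allylic oxidation with catalytic SeO2: the ene reaction at C7=C8 can abstract hydrogen only from C12 on the disubstituted terminus (C9 bears none) and the [2,3]-shift gives the primary allylic alcohol 19, which the TEMPO/oxoammonium oxidation converts to the enal selectively over the hindered secondary 6β- and tertiary 9α-hydroxyls.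

Step 12
Reactants: 21 (2E,4E)-hexa-2,4-dienal; 22 malonic acid
Product: 24 (2E,4E,6E)-octa-2,4,6-trienoic acid, via dienylidenemalonic acid 23 (not isolated)
Conditions: pyridine, piperidine (0.1 equiv), 90 °C
Reagents that add atoms: none
Why: Knoevenagel–Doebner condensation with decarboxylation in pyridine gives the thermodynamically favoured E geometry at the new C2=C3 bond and leaves the E,E-diene of the aldehyde unchanged.

Step 13
Reactants: 20 allyl 6β,9α-dihydroxy-12-oxodrim-7-en-11-oate; 24 (2E,4E,6E)-octa-2,4,6-trienoic acid
Product: 26 allyl 9α-hydroxy-6β-[(2E,4E,6E)-octa-2,4,6-trienoyloxy]-12-oxodrim-7-en-11-oate, via mixed anhydride 25 (not isolated)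
Conditions: 24 (2 equiv), 2,4,6-trichlorobenzoyl chloride (2 equiv), Et3N (3 equiv), toluene, 25 °C; then 20, 4-(dimethylamino)pyridine (2 equiv), toluene, 40 °C
Reagents that add atoms: none
Why: Yamaguchi esterification: mixed anhydride 25 passes the trienoyl group through the acylpyridinium ion to the axial 6β secondary hydroxyl with retention at C6, while the tertiary 9α-hydroxyl is too hindered to compete and the mild base keeps the triene geometry.

Step 14
Reactants: 26 allyl 9α-hydroxy-6β-[(2E,4E,6E)-octa-2,4,6-trienoyloxy]-12-oxodrim-7-en-11-oate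
Product: 27 ustusoic acid B [(5S,6R,9S,10S)-9α-hydroxy-6β-[(2E,4E,6E)-octa-2,4,6-trienoyloxy]-12-oxodrim-7-en-11-oic acid]
Conditions: Pd(PPh3)4 (5 mol%), N-methylaniline (3 equiv), THF, 0 → 25 °C; pH 4 buffer work-up
Reagents that add atoms: none
Why: Tsuji–Trost deallylation: zerovalent palladium ionises the unhindered allyl ester to a π-allyl complex that N-methylaniline captures, releasing the C11 acid under neutral conditions; the ring-bound secondary allylic trienoate on the electron-poor trisubstituted alkene should ionise far more slowly, and the enal, triene and tertiary alcohol are untouched.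

Compound list
1 | methyl 2-(benzyloxy)acetate | COC(=O)COCc1ccccc1 | starting material
2 | 4,4-dimethoxybutan-2-one | CC(=O)CC(OC)OC | starting material
3 | lithium enolate of 1 (lithium 2-(benzyloxy)-1-methoxyethen-1-olate) | [Li+].COC([O-])=COCc1ccccc1 | intermediate (not isolated)
4 | methyl 2-(benzyloxy)-3-hydroxy-5,5-dimethoxy-3-methylpentanoate (racemic diastereomer mixture) | COC(=O)C(OCc1ccccc1)C(C)(O)CC(OC)OC | intermediate
5 | methyl 2-(benzyloxy)-3-methyl-5-oxopent-3-enoate (E/Z mixture) | COC(=O)C(OCc1ccccc1)C(C)=CC=O | intermediate (not isolated)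
6 | 3-(benzyloxy)-4-methyl-2H-pyran-2-one | CC1=C(OCc2ccccc2)C(=O)OC=C1 | intermediate
7 | 3-hydroxy-4-methyl-2H-pyran-2-one | CC1=C(O)C(=O)OC=C1 | intermediate (key-step precursor)
8 | 2,4,4-trimethylcyclohex-2-en-1-one | CC1=CC(C)(C)CCC1=O | starting material (key-step precursor)
9 | 4-methyl-6-(2,6,6-trimethyl-3-oxidocyclohex-2-en-1-yl)-2H-pyran-2,3(6H)-dione, the C5–C6-bonded Michael-adduct enolate (anion; counter-ion is the protonated catalyst) | CC1=C([O-])CCC(C)(C)[C@H]1[C@@H]2OC(=O)C(=O)C(C)=C2 | intermediate (not isolated)
10 | 9α-hydroxy-1-oxo-5β-drim-7-eno-11,6β-lactone, (5R,6R,9R,10S); cis-fused, 10β-methyl, 5β-H, lactone bridge on the β-face | O3[C@@H]1C=C(C)[C@](O)(C3=O)[C@@]2(C)C(=O)CCC(C)(C)[C@@H]12 | intermediate (key-step product)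
11 | C1 (4-methylphenyl)sulfonylhydrazone of 10 (C=N geometry immaterial) | O3[C@@H]1C=C(C)[C@](O)(C3=O)[C@@]2(C)C(=NNS(=O)(=O)c4ccc(C)cc4)CCC(C)(C)[C@@H]12 | intermediate
12 | 1-[2-(4-methylphenylsulfonyl)hydrazinyl]-9α-hydroxy-5β-drim-7-eno-11,6β-lactone (C1 configuration immaterial) | O3[C@@H]1C=C(C)[C@](O)(C3=O)[C@@]2(C)C(NNS(=O)(=O)c4ccc(C)cc4)CCC(C)(C)[C@@H]12 | intermediate (not isolated)
13 | 9α-hydroxy-5β-drim-7-eno-11,6β-lactone | O3[C@@H]1C=C(C)[C@](O)(C3=O)[C@@]2(C)CCCC(C)(C)[C@@H]12 | intermediate
14 | allyl 6β,9α-dihydroxy-5β-drim-7-en-11-oate | O[C@@H]1C=C(C)[C@](O)(C(=O)OCC=C)[C@@]2(C)CCCC(C)(C)[C@@H]12 | intermediate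
15 | allyl 9α-hydroxy-6-oxo-5β-drim-7-en-11-oate | O=C1C=C(C)[C@](O)(C(=O)OCC=C)[C@@]2(C)CCCC(C)(C)[C@@H]12 | intermediate
16 | dilithium salt of allyl 6,9α-dihydroxydrima-5,7-dien-11-oate (C6 enolate, C9 alkoxide) | [Li+].[Li+].[O-]C1=C2C(C)(C)CCC[C@]2(C)[C@@]([O-])(C(=O)OCC=C)C(C)=C1 | intermediate (not isolated)
17 | allyl 9α-hydroxy-6-oxodrim-7-en-11-oate (5α-H, trans-fused) | O=C1C=C(C)[C@](O)(C(=O)OCC=C)[C@@]2(C)CCCC(C)(C)[C@H]12 | intermediate
18 | allyl 6β,9α-dihydroxydrim-7-en-11-oate | O[C@@H]1C=C(C)[C@](O)(C(=O)OCC=C)[C@@]2(C)CCCC(C)(C)[C@H]12 | intermediate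
19 | allyl 6β,9α,12-trihydroxydrim-7-en-11-oate | O[C@@H]1C=C(CO)[C@](O)(C(=O)OCC=C)[C@@]2(C)CCCC(C)(C)[C@H]12 | intermediate (not isolated)
20 | allyl 6β,9α-dihydroxy-12-oxodrim-7-en-11-oate | O[C@@H]1C=C(C=O)[C@](O)(C(=O)OCC=C)[C@@]2(C)CCCC(C)(C)[C@H]12 | intermediate
21 | (2E,4E)-hexa-2,4-dienal | C/C=C/C=C/C=O | starting material
22 | malonic acid | OC(=O)CC(=O)O | starting material
23 | 2-[(2E,4E)-hexa-2,4-dien-1-ylidene]malonic acid | C/C=C/C=C/C=C(C(=O)O)C(=O)O | intermediate (not isolated)
24 | (2E,4E,6E)-octa-2,4,6-trienoic acid | C/C=C/C=C/C=C/C(=O)O | intermediate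
25 | (2E,4E,6E)-octa-2,4,6-trienoic 2,4,6-trichlorobenzoic anhydride | C/C=C/C=C/C=C/C(=O)OC(=O)c1c(Cl)cc(Cl)cc1Cl | intermediate (not isolated)
26 | allyl 9α-hydroxy-6β-[(2E,4E,6E)-octa-2,4,6-trienoyloxy]-12-oxodrim-7-en-11-oate | C/C=C/C=C/C=C/C(=O)O[C@@H]1C=C(C=O)[C@](O)(C(=O)OCC=C)[C@@]2(C)CCCC(C)(C)[C@H]12 | intermediate
27 | ustusoic acid B, (5S,6R,9S,10S)-9α-hydroxy-6β-[(2E,4E,6E)-octa-2,4,6-trienoyloxy]-12-oxodrim-7-en-11-oic acid | C/C=C/C=C/C=C/C(=O)O[C@@H]1C=C(C=O)[C@](O)(C(=O)O)[C@@]2(C)CCCC(C)(C)[C@H]12 | target

Total step count: 14. Longest linear sequence: 13 steps (steps 1–11, 13 and 14; step 12 is the side-chain branch).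

Steps most likely to fail

1. Step 4 (Proposed new method). The conjugate addition at the neopentyl-type enone β-carbon may be too slow. The aldol closure may be undone by retro-aldol and retro-Michael fragmentation. Endo/exo or enone-face control may be insufficient. Fallback (known chemistry): setting out from 6, with 8, the benzyl-protected pyranone is used as a neutral diene in a thermal Diels–Alder reaction under 1.2–1.5 GPa (neat 8, 50 °C). This is a known class of cycloaddition for 3-oxygenated 2-pyranones and for 2-methyl- and 4,4-dimethylcyclohexenones, which gives isolable bridged lactones with the same regiochemistry and endo preference. It should give racemic 9α-(benzyloxy)-1-oxo-5β-drim-7-eno-11,6β-lactone F1, whose enantiomers are separated by preparative chromatography on a chiral stationary phase. BCl3 (CH2Cl2, −78 °C) then cleaves the benzyl ether and the route is rejoined at 10; steps 3 and 4 are bypassed.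

2. Step 9. Deprotonation may be incomplete or may occur at the C12 methyl (γ) in place of the hindered H-5, and partial re-equilibration during the quench would leave cis-fused material. Fallback: setting out from 15, thermodynamic equilibration replaces kinetic protonation. DBU (0.5 equiv) in toluene at 60 °C interconverts the C5 epimers through the same dienolate. The trans-fused Δ7-6-ketone is the favoured epimer in the related steroid series, though the C4 gem-dimethyl group may reduce that bias here. 17 is separated by chromatography and recovered 15 is re-submitted. The route is rejoined at 17 and no new compound is made (F0).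

3. Step 5. Condensation at the α-quaternary C1 ketone may be slow, so that heat- or acid-induced retro-aldol opening of ring B competes. Fallback: setting out from 10, the ketone is converted with ethane-1,2-dithiol and BF3·OEt2 (CH2Cl2, 0 °C) into 9α-hydroxy-1,1-(ethane-1,2-diyldisulfanediyl)-5β-drim-7-eno-11,6β-lactone F2. This is desulfurised with acetone-deactivated Raney Ni in EtOH (Mozingo reduction), which rejoins the route at 13; steps 5 and 6 are bypassed.

Further compounds
F1 | step 4 | 9α-(benzyloxy)-1-oxo-5β-drim-7-eno-11,6β-lactone (formed as the racemate; the enantiomer drawn is carried on after resolution) | O3[C@@H]1C=C(C)[C@](OCc4ccccc4)(C3=O)[C@@]2(C)C(=O)CCC(C)(C)[C@@H]12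
F0 | step 9 | none | none
F2 | step 5 | 9α-hydroxy-1,1-(ethane-1,2-diyldisulfanediyl)-5β-drim-7-eno-11,6β-lactone (C1 dithiolane of 10) | O3[C@@H]1C=C(C)[C@](O)(C3=O)[C@@]2(C)C4(SCCS4)CCC(C)(C)[C@@H]12
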